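**Retrosynthetic overview**

- Ring A is hexasubstituted: OMe at C1 sits between CH3 (C2) and the isobutyryl carbon (C6), and the bridge CH2 (C4) sits between the OH groups at C3 and C5. This order is built by construction, not by substitution or selective O-methylation of a phloroglucinol.
- Robustaol A ⇒ late CHO at ring B C3′ (Vilsmeier), O-debenzylation, O-desilylation, isovaleryl at ring B C5′ (Friedel–Crafts), isobutyryl at ring A C6 (phenol-directed formylation, Grignard addition, oxidation) ⇒ a ring A phenol with C6–H.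
- Ring A ⇒ benzannulation of 3-methoxy-2-methylcyclobutenone with the siloxyalkyne TIPSO–C≡C–CH2–Ar that carries ring B; it forms C4–C5 and C2–C3 and closes C5–C6 by six-electron electrocyclisation.
- Siloxyalkyne ⇒ ethyl arylacetate (ynolate formation, O-silylation) ⇒ 2,4,6-tris(benzyloxy)benzaldehyde ⇒ 3,5-bis(benzyloxy)phenol + benzyl bromide; cyclobutenone ⇒ 2-methylcyclobutane-1,3-dione ⇒ methylketene + ethoxyethyne.
- Ring order: ring B is bought as the dibenzyl ether of phloroglucinol; the four-membered ring is made first; ring A is the only ring closed later, in step 9.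

Key step: step 9

Remark on the chemistry: robustaol A has no stereocentre. The stereogenic elements of intermediates 4, 12, 18 and 24 are not controlled and are erased downstream, so their SMILES carry no descriptors.

Remark on the chemistry: 3,5-bis(benzyloxy)phenol is assumed to be commercially available and is taken as the ring B starting material. One O-benzylation then completes the triether, and the C-benzylation that free phloroglucinol suffers is avoided.

**Route**

Step 1
Reactants: 1 propanoyl chloride; 2 ethoxyethyne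
Product: 4 3-ethoxy-4-methylcyclobut-2-en-1-one (racemic), via methylketene 3 (not isolated)
Conditions: Et3N, Et2O, 0 °C→rt, slow addition of 1
Reagents that add atoms: none
Why: Ketene–alkyne [2+2] cycloaddition, in which methylketene from in situ dehydrochlorination bonds through its carbonyl carbon to the nucleophilic CH terminus of the ynol ether.

Step 2
Reactants: 4 3-ethoxy-4-methylcyclobut-2-en-1-one
Product: 5 3-hydroxy-2-methylcyclobut-2-en-1-one (enol form of 2-methylcyclobutane-1,3-dione)
Conditions: 1 M aq HCl, THF, 0 °C→rt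
Reagents that add atoms: water, O
Why: Acid hydrolysis of the vinylogous ester gives the symmetric 1,3-dione, which re-enolises toward the methyl-bearing carbon and so moves the methyl group onto the enone α-carbon.

Step 3
Reactants: 5 3-hydroxy-2-methylcyclobut-2-en-1-one
Product: 6 3-methoxy-2-methylcyclobut-2-en-1-one
Conditions: TMSCHN2, MeOH/Et2O, 0 °C
Reagents that add atoms: trimethylsilyldiazomethane, C[Si](C)(C)C=[N+]=[N-]
Why: Diazoalkane O-methylation of the strongly acidic vinylogous acid, which avoids C-methylation and ring opening; either oxygen of the symmetric dione gives the same enol ether.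

Step 4
Reactants: 7 3,5-bis(benzyloxy)phenol; 8 benzyl bromide
Product: 9 1,3,5-tris(benzyloxy)benzene
Conditions: K2CO3, DMF, rt→60 °C
Reagents that add atoms: none
Why: Williamson etherification of the one remaining phenol; with two oxygens already benzylated the phenoxide reacts at oxygen, so C-benzylation should be minor.

Step 5
Reactants: 9 1,3,5-tris(benzyloxy)benzene
Product: 11 2,4,6-tris(benzyloxy)benzaldehyde, via iminium salt 10 (not isolated)
Conditions: POCl3, DMF, 0 °C→rt; then H2O, 60 °C
Reagents that add atoms: N,N-dimethylformamide, CN(C)C=O; water, O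
Why: Vilsmeier–Haack formylation of a phloroglucinol triether stops at the mono-aldehyde because the iminium group deactivates the ring.

Step 6
Reactants: 11 2,4,6-tris(benzyloxy)benzaldehyde
Product: 12 1,3,5-tris(benzyloxy)-2-[2-(methanesulfinyl)-2-(methylsulfanyl)ethenyl]benzene
Conditions: MeS(O)CH2SMe, Triton B (cat.), THF, reflux
Reagents that add atoms: methyl (methylsulfanyl)methyl sulfoxide (FAMSO), CSCS(C)=O
Why: Base-catalysed Knoevenagel-type condensation of the acidic CH2 of FAMSO with the aldehyde gives the ketene dithioacetal S-oxide, the first half of the FAMSO arylacetic ester synthesis.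

Step 7
Reactants: 12 ketene dithioacetal S-oxide
Product: 13 ethyl [2,4,6-tris(benzyloxy)phenyl]acetate
Conditions: dry HCl, EtOH, rt→50 °C
Reagents that add atoms: ethanol, CCO
Why: Acid ethanolysis of the ketene dithioacetal S-oxide (Pummerer-type transfer of the oxidation level from sulfur to carbon) should give the arylacetic ester and dimethyl disulfide under conditions that benzyl aryl ethers tolerate.

Step 8
Reactants: 13 ethyl [2,4,6-tris(benzyloxy)phenyl]acetate
Product: 16 triisopropyl({3-[2,4,6-tris(benzyloxy)phenyl]prop-1-yn-1-yl}oxy)silane, via dibromo enolate 14 (not isolated), via lithium ynolate 15 (not isolated)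
Conditions: CH2Br2, LiTMP, THF, −78 °C; LiHMDS, −78→−20 °C; n-BuLi, −78 °C→rt; TIPSCl, −78 °C→rt
Reagents that add atoms: dibromomethane, BrCBr; chlorotriisopropylsilane, CC(C)[Si](Cl)(C(C)C)C(C)C
Why: Kowalski ester homologation stopped at the ynolate: dibromomethyllithium adds to the ester, Br–Li exchange on enolate 14 triggers a 1,2-shift of the arylmethyl group to ynolate 15, and the bulky TIPSCl silylates on oxygen to give the siloxyalkyne, which is used promptly without acidic silica.

Step 9
Reactants: 6 3-methoxy-2-methylcyclobut-2-en-1-one (1.5 equiv); 16 siloxyalkyne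
Product: 21 5-methoxy-4-methyl-3-[(triisopropylsilyl)oxy]-2-{[2,4,6-tris(benzyloxy)phenyl]methyl}phenol, via vinylketene 17 (not isolated), via vinylcyclobutenone 18 (not isolated), via dienylketene 19 (not isolated), via cyclohexadienone 20 (not isolated)
Conditions: toluene (0.5 M), 80 °C then 110 °C, sealed tube, Ar
Reagents that add atoms: none
Why: Heating opens cyclobutenone 6 by conrotatory four-electron electrocyclic ring opening to vinylketene 17, whose ketene C=C adds [2+2] to the electron-rich siloxyalkyne 16 to give 4-vinylcyclobutenone 18, and a second four-electron opening gives dienylketene 19. Ring A, a six-membered carbocycle, then closes by thermal disrotatory six-electron electrocyclisation of 19 between the ketene carbon (C5) and the methylene terminus (C6), and cyclohexadienone 20 tautomerises to phenol 21. The closest known reaction type is the Danheiser benzannulation of cyclobutenones with trialkylsiloxyalkynes, which is established for highly substituted resorcinol monosilyl ethers. No stereocentre is created, since the one stereocentre of 18 is erased on ring opening. The single selectivity needed is the regiochemistry of the ketene–alkyne [2+2]: the O-silyl group polarises 16 so that its benzyl-bearing carbon (C4) bonds to the ketene carbonyl carbon (C5) and its oxygenated carbon (C3) bonds to the methyl-bearing carbon (C2). The only free phenol therefore appears at C5, next to the single unsubstituted ring carbon C6.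

Step 10
Reactants: 21 ring A phenol
Product: 23 2-hydroxy-6-methoxy-5-methyl-4-[(triisopropylsilyl)oxy]-3-{[2,4,6-tris(benzyloxy)phenyl]methyl}benzaldehyde, via hydroxymethylphenol 22 (not isolated)
Conditions: MgCl2, Et3N, (CH2O)n, MeCN, reflux; dilute HCl work-up
Reagents that add atoms: formaldehyde (as paraformaldehyde), C=O
Why: Casnati–Skattebøl ortho-formylation, in which the magnesium phenoxide delivers formaldehyde only to the carbon ortho to the phenol (ring A C6, ring B has no phenol) and a second formaldehyde oxidises the salicyl alcohol 22 by hydride transfer.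

Step 11
Reactants: 23 salicylaldehyde
Product: 24 2-(1-hydroxy-2-methylpropyl)-3-methoxy-4-methyl-5-[(triisopropylsilyl)oxy]-6-{[2,4,6-tris(benzyloxy)phenyl]methyl}phenol (racemic carbinol)
Conditions: i-PrMgCl (3 equiv), LaCl3·2LiCl, THF, 0 °C; aq NH4Cl
Reagents that add atoms: isopropylmagnesium chloride, CC(C)[Mg]Cl
Why: Grignard 1,2-addition to the aldehyde, with the lanthanum salt favouring addition over β-hydride reduction; the carbinol centre is formed racemic and is removed in step 12, and the crude acid-labile carbinol is carried on without chromatography.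

Step 12
Reactants: 24 carbinol
Product: 25 1-{2-hydroxy-6-methoxy-5-methyl-4-[(triisopropylsilyl)oxy]-3-{[2,4,6-tris(benzyloxy)phenyl]methyl}phenyl}-2-methylpropan-1-one
Conditions: MnO2 (activated, excess), CH2Cl2, rt
Reagents that add atoms: none
Why: MnO2 oxidation of the benzylic alcohol under neutral heterogeneous conditions should spare the silyl and benzyl ethers and avoid acid-triggered ortho-quinone methide formation.

Step 13
Reactants: 25 ring A ketone
Product: 26 1-{2-hydroxy-6-methoxy-5-methyl-3-{[2,4,6-tris(benzyloxy)-3-(3-methylbutanoyl)phenyl]methyl}-4-[(triisopropylsilyl)oxy]phenyl}-2-methylpropan-1-one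
Conditions: isovaleric acid, TFAA, CH2Cl2, 0 °C→rt; aq NaHCO3 work-up
Reagents that add atoms: 3-methylbutanoic acid, CC(C)CC(O)=O
Why: Friedel–Crafts acylation by the mixed trifluoroacetic anhydride without a Lewis acid: ring A has no free CH, the two open positions of ring B are equivalent, and the first acyl group deactivates the ring against a second.

Step 14
Reactants: 26 bis-ketone
Product: 27 1-{2,4-dihydroxy-6-methoxy-5-methyl-3-{[2,4,6-tris(benzyloxy)-3-(3-methylbutanoyl)phenyl]methyl}phenyl}-2-methylpropan-1-one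
Conditions: TBAF, AcOH, THF, 0 °C→rt
Reagents that add atoms: none
Why: Fluoride cleavage of the aryl silyl ether, buffered with acetic acid so that no free phenoxide persists next to the methylene bridge.

Step 15
Reactants: 27 tribenzyl ether
Product: 28 1-{3-{[2,6-dihydroxy-4-methoxy-3-methyl-5-(2-methylpropanoyl)phenyl]methyl}-2,4,6-trihydroxyphenyl}-3-methylbutan-1-one
Conditions: H2 (1 atm), Pd/C, EtOAc/MeOH, rt
Reagents that add atoms: none
Why: Catalytic hydrogenolysis removes the three benzyl ethers under neutral conditions; the hydrogen-bonded ortho-hydroxyaryl ketones and the aryl methyl ether are not expected to react.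

Step 16
Reactants: 28 des-formyl precursor
Product: 30 robustaol A, via iminium salt 29 (not isolated)
Conditions: POCl3, DMF, EtOAc, 0 °C→rt; then H2O, 60 °C
Reagents that add atoms: N,N-dimethylformamide, CN(C)C=O; water, O
Why: Vilsmeier–Haack formylation of an acylphloroglucinol: ring B C3′ is the only aromatic CH in the molecule, and any O-formyl groups hydrolyse during the aqueous heating.

**Compound list**

1 | propanoyl chloride | CCC(Cl)=O | starting material
2 | ethoxyethyne | CCOC#C | starting material
3 | methylketene (prop-1-en-1-one, formed in situ) | CC=C=O | intermediate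
4 | 3-ethoxy-4-methylcyclobut-2-en-1-one (racemic) | CCOC1=CC(=O)C1C | intermediate
5 | 3-hydroxy-2-methylcyclobut-2-en-1-one | CC1=C(O)CC1=O | intermediate
6 | 3-methoxy-2-methylcyclobut-2-en-1-one | COC1=C(C)C(=O)C1 | intermediate
7 | 3,5-bis(benzyloxy)phenol | Oc1cc(OCc2ccccc2)cc(OCc2ccccc2)c1 | starting material
8 | benzyl bromide | BrCc1ccccc1 | starting material
9 | 1,3,5-tris(benzyloxy)benzene | c1ccc(COc2cc(OCc3ccccc3)cc(OCc3ccccc3)c2)cc1 | intermediate
10 | {[2,4,6-tris(benzyloxy)phenyl]methylidene}dimethylammonium chloride (formed in situ) | C[N+](C)=Cc1c(OCc2ccccc2)cc(OCc2ccccc2)cc1OCc1ccccc1.[Cl-] | intermediate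
11 | 2,4,6-tris(benzyloxy)benzaldehyde | O=Cc1c(OCc2ccccc2)cc(OCc2ccccc2)cc1OCc1ccccc1 | intermediate
12 | 1,3,5-tris(benzyloxy)-2-[2-(methanesulfinyl)-2-(methylsulfanyl)ethenyl]benzene (geometry and sulfur configuration not controlled) | CSC(=Cc1c(OCc2ccccc2)cc(OCc2ccccc2)cc1OCc1ccccc1)S(C)=O | intermediate
13 | ethyl [2,4,6-tris(benzyloxy)phenyl]acetate | CCOC(=O)Cc1c(OCc2ccccc2)cc(OCc2ccccc2)cc1OCc1ccccc1 | intermediate
14 | lithium 1,1-dibromo-3-[2,4,6-tris(benzyloxy)phenyl]prop-1-en-2-olate (formed in situ) | [Li]OC(Cc1c(OCc2ccccc2)cc(OCc2ccccc2)cc1OCc1ccccc1)=C(Br)Br | intermediate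
15 | lithium 3-[2,4,6-tris(benzyloxy)phenyl]prop-1-yn-1-olate (formed in situ) | [Li]OC#CCc1c(OCc2ccccc2)cc(OCc2ccccc2)cc1OCc1ccccc1 | intermediate
16 | triisopropyl({3-[2,4,6-tris(benzyloxy)phenyl]prop-1-yn-1-yl}oxy)silane | CC(C)[Si](C(C)C)(C(C)C)OC#CCc1c(OCc2ccccc2)cc(OCc2ccccc2)cc1OCc1ccccc1 | intermediate
17 | 3-methoxy-2-methylbuta-1,3-dien-1-one (vinylketene, formed in situ) | COC(=C)C(C)=C=O | intermediate
18 | 4-(1-methoxyethenyl)-4-methyl-3-[(triisopropylsilyl)oxy]-2-{[2,4,6-tris(benzyloxy)phenyl]methyl}cyclobut-2-en-1-one (racemic, formed in situ) | COC(=C)C1(C)C(=O)C(Cc2c(OCc3ccccc3)cc(OCc3ccccc3)cc2OCc2ccccc2)=C1O[Si](C(C)C)(C(C)C)C(C)C | intermediate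
19 | (3E)-5-methoxy-4-methyl-3-[(triisopropylsilyl)oxy]-2-{[2,4,6-tris(benzyloxy)phenyl]methyl}hexa-1,3,5-trien-1-one (dienylketene, vinyl and ketene carbons cis, formed in situ) | COC(=C)/C(C)=C(O[Si](C(C)C)(C(C)C)C(C)C)\C(Cc1c(OCc2ccccc2)cc(OCc2ccccc2)cc1OCc1ccccc1)=C=O | intermediate
20 | 5-methoxy-4-methyl-3-[(triisopropylsilyl)oxy]-2-{[2,4,6-tris(benzyloxy)phenyl]methyl}cyclohexa-2,4-dien-1-one (formed in situ) | COC1=C(C)C(O[Si](C(C)C)(C(C)C)C(C)C)=C(Cc2c(OCc3ccccc3)cc(OCc3ccccc3)cc2OCc2ccccc2)C(=O)C1 | intermediate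
21 | 5-methoxy-4-methyl-3-[(triisopropylsilyl)oxy]-2-{[2,4,6-tris(benzyloxy)phenyl]methyl}phenol | COc1cc(O)c(Cc2c(OCc3ccccc3)cc(OCc3ccccc3)cc2OCc2ccccc2)c(O[Si](C(C)C)(C(C)C)C(C)C)c1C | intermediate
22 | 2-(hydroxymethyl)-3-methoxy-4-methyl-5-[(triisopropylsilyl)oxy]-6-{[2,4,6-tris(benzyloxy)phenyl]methyl}phenol (formed in situ) | COc1c(CO)c(O)c(Cc2c(OCc3ccccc3)cc(OCc3ccccc3)cc2OCc2ccccc2)c(O[Si](C(C)C)(C(C)C)C(C)C)c1C | intermediate
23 | 2-hydroxy-6-methoxy-5-methyl-4-[(triisopropylsilyl)oxy]-3-{[2,4,6-tris(benzyloxy)phenyl]methyl}benzaldehyde | COc1c(C=O)c(O)c(Cc2c(OCc3ccccc3)cc(OCc3ccccc3)cc2OCc2ccccc2)c(O[Si](C(C)C)(C(C)C)C(C)C)c1C | intermediate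
24 | 2-(1-hydroxy-2-methylpropyl)-3-methoxy-4-methyl-5-[(triisopropylsilyl)oxy]-6-{[2,4,6-tris(benzyloxy)phenyl]methyl}phenol (racemic) | COc1c(C(O)C(C)C)c(O)c(Cc2c(OCc3ccccc3)cc(OCc3ccccc3)cc2OCc2ccccc2)c(O[Si](C(C)C)(C(C)C)C(C)C)c1C | intermediate
25 | 1-{2-hydroxy-6-methoxy-5-methyl-4-[(triisopropylsilyl)oxy]-3-{[2,4,6-tris(benzyloxy)phenyl]methyl}phenyl}-2-methylpropan-1-one | COc1c(C(=O)C(C)C)c(O)c(Cc2c(OCc3ccccc3)cc(OCc3ccccc3)cc2OCc2ccccc2)c(O[Si](C(C)C)(C(C)C)C(C)C)c1C | intermediate
26 | 1-{2-hydroxy-6-methoxy-5-methyl-3-{[2,4,6-tris(benzyloxy)-3-(3-methylbutanoyl)phenyl]methyl}-4-[(triisopropylsilyl)oxy]phenyl}-2-methylpropan-1-one | COc1c(C(=O)C(C)C)c(O)c(Cc2c(OCc3ccccc3)cc(OCc3ccccc3)c(C(=O)CC(C)C)c2OCc2ccccc2)c(O[Si](C(C)C)(C(C)C)C(C)C)c1C | intermediate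
27 | 1-{2,4-dihydroxy-6-methoxy-5-methyl-3-{[2,4,6-tris(benzyloxy)-3-(3-methylbutanoyl)phenyl]methyl}phenyl}-2-methylpropan-1-one | COc1c(C(=O)C(C)C)c(O)c(Cc2c(OCc3ccccc3)cc(OCc3ccccc3)c(C(=O)CC(C)C)c2OCc2ccccc2)c(O)c1C | intermediate
28 | 1-{3-{[2,6-dihydroxy-4-methoxy-3-methyl-5-(2-methylpropanoyl)phenyl]methyl}-2,4,6-trihydroxyphenyl}-3-methylbutan-1-one | COc1c(C(=O)C(C)C)c(O)c(Cc2c(O)cc(O)c(C(=O)CC(C)C)c2O)c(O)c1C | intermediate
29 | ring B C3′ dimethyliminium chloride of 28 (formed in situ) | COc1c(C)c(O)c(Cc2c(O)c(C=[N+](C)C)c(O)c(C(=O)CC(C)C)c2O)c(O)c1C(=O)C(C)C.[Cl-] | intermediate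
30 | robustaol A, 3-{[2,6-dihydroxy-4-methoxy-3-methyl-5-(2-methylpropanoyl)phenyl]methyl}-2,4,6-trihydroxy-5-(3-methylbutanoyl)benzaldehyde | COc1c(C)c(O)c(Cc2c(O)c(C=O)c(O)c(C(=O)CC(C)C)c2O)c(O)c1C(=O)C(C)C | target

**Step count**

Total: 16 steps. Longest linear sequence: 13 steps (steps 4 to 16, from 3,5-bis(benzyloxy)phenol); the cyclobutenone branch (steps 1 to 3) joins at step 9.

**Steps most likely to fail, with fallbacks**

Step 9 (benzannulation). The methoxy group makes cyclobutenone 6 a vinylogous ester, so its four-electron ring opening may be slow. The siloxyalkyne could then isomerise by silyl shift or the ketene could dimerise before the [2+2] capture, and the product phenol may also trap vinylketene as an aryl ester. The fallback sets out from siloxyalkyne 16 and comes back at phenol 21; it makes the same vinylketene 17 at low temperature from an acyclic acid chloride instead of from the four-membered ring. Commercial methyl 2-methyl-3-oxobutanoate is treated with HC(OMe)3 and catalytic H2SO4 in MeOH to give methyl (2E)-3-methoxy-2-methylbut-2-enoate F1. Saponification (KOH, aqueous MeOH, careful acidification) gives (2E)-3-methoxy-2-methylbut-2-enoic acid F2. Oxalyl chloride with catalytic DMF gives (2E)-3-methoxy-2-methylbut-2-enoyl chloride F3. Slow addition of Et3N to F3 and 16 in toluene at 0 °C→rt should cause 1,4-dehydrochlorination to 17, which is trapped as 18; warming to 80 °C then completes the opening and electrocyclisation to 21.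

Step 8 (ynolate formation and silylation). The arylacetate has acidic benzylic α-hydrogens, so enolisation may compete with addition of dibromomethyllithium, and excess alkyllithium may attack the benzyl ethers on warming. The fallback sets out from ester 13 and comes back at siloxyalkyne 16. i-Bu2AlH (DIBAL-H) in CH2Cl2 at −78 °C reduces 13 to [2,4,6-tris(benzyloxy)phenyl]acetaldehyde F4. The Ohira–Bestmann reagent (dimethyl (1-diazo-2-oxopropyl)phosphonate, K2CO3, MeOH) converts it into 1,3,5-tris(benzyloxy)-2-(prop-2-yn-1-yl)benzene F5. Deprotonation of F5 with LiHMDS and oxidation of the lithium acetylide with lithium tert-butyl peroxide (from t-BuOOH and LiHMDS, THF, −78→0 °C) gives ynolate 15, which TIPSOTf silylates at −78 °C to 16.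

Step 13 (acylation of ring B). The methylene bridge joins two strongly activated rings, so under the acidic mixed-anhydride conditions ipso attack or protonation at a bridge-bearing carbon may split the diarylmethane, and the ring A phenol may be O-acylated. The fallback sets out from ketone 25 and comes back at bis-ketone 26, building the isovaleryl group in three non-acidic operations. Vilsmeier–Haack reaction (POCl3, DMF, 0 °C→rt) on ring B gives the iminium salt F6, hydrolysed on aqueous work-up to the ring B aldehyde F7. Isobutylmagnesium chloride with LaCl3·2LiCl in THF at 0 °C adds to the aldehyde only, since the hindered, phenoxide-conjugated ring A ketone should not react, and gives the carbinol F8. MnO2 in CH2Cl2 oxidises F8 to 26.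

**Further compounds**

F1 | step 9 | methyl (2E)-3-methoxy-2-methylbut-2-enoate | CO/C(C)=C(\C)C(=O)OC
F2 | step 9 | (2E)-3-methoxy-2-methylbut-2-enoic acid | CO/C(C)=C(\C)C(O)=O
F3 | step 9 | (2E)-3-methoxy-2-methylbut-2-enoyl chloride | CO/C(C)=C(\C)C(Cl)=O
F4 | step 8 | [2,4,6-tris(benzyloxy)phenyl]acetaldehyde | O=CCc1c(OCc2ccccc2)cc(OCc2ccccc2)cc1OCc1ccccc1
F5 | step 8 | 1,3,5-tris(benzyloxy)-2-(prop-2-yn-1-yl)benzene | C#CCc1c(OCc2ccccc2)cc(OCc2ccccc2)cc1OCc1ccccc1
F6 | step 13 | ring B dimethyliminium chloride of 25 | COc1c(C(=O)C(C)C)c(O)c(Cc2c(OCc3ccccc3)cc(OCc3ccccc3)c(C=[N+](C)C)c2OCc2ccccc2)c(O[Si](C(C)C)(C(C)C)C(C)C)c1C.[Cl-]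
F7 | step 13 | 2,4,6-tris(benzyloxy)-3-{[2-hydroxy-4-methoxy-5-methyl-3-(2-methylpropanoyl)-6-[(triisopropylsilyl)oxy]phenyl]methyl}benzaldehyde | COc1c(C(=O)C(C)C)c(O)c(Cc2c(OCc3ccccc3)cc(OCc3ccccc3)c(C=O)c2OCc2ccccc2)c(O[Si](C(C)C)(C(C)C)C(C)C)c1C
F8 | step 13 | 1-{2-hydroxy-6-methoxy-5-methyl-3-{[2,4,6-tris(benzyloxy)-3-(1-hydroxy-3-methylbutyl)phenyl]methyl}-4-[(triisopropylsilyl)oxy]phenyl}-2-methylpropan-1-one (racemic) | COc1c(C(=O)C(C)C)c(O)c(Cc2c(OCc3ccccc3)cc(OCc3ccccc3)c(C(O)CC(C)C)c2OCc2ccccc2)c(O[Si](C(C)C)(C(C)C)C(C)C)c1C
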